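In the 40 min that count here, the candidate steps let the impurity turn free catalyst into spent catalyst, so you count turnovers of what the impurity can't take.

| flask | solid substrate | partner | free catalyst | impurity | remark | time |
|---|---|---|---|---|---|---|
| Saturday's | 0.33 M | 1.3 M | 91 mM | 85 mM | run made earlier |  |
| Sunday's | 1.3 M | 1.3 M | 91 mM | 85 mM | run made earlier |  |
| flask | 0.65 M | 1.30 M | 91 mM | 85 mM |  | 40 min |

| run | time / min | product / % |
|---|---|---|
| Saturday's | 6.00 | 0 |
| Saturday's | 12.0 | 1.5 |
| Saturday's | 20.0 | 4.1 |
| Saturday's | 25.0 | 4.7 |
| Saturday's | 30.0 | 5.2 |
| Saturday's | 40.0 | 7.9 |
| Sunday's | 2.50 | 0.1 |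
| Sunday's | 8.00 | 0.5 |
| Sunday's | 15.0 | 0.1 |
| Sunday's | 20.0 | 1.2 |
| Sunday's | 30.0 | 0.4 |
| Sunday's | 40.0 | 1.5 |

(each reading ± 0.5 percentage points)

1. product at 40 min, in percent of the solid substrate charged
2. the change that raises the amount of product at 40 min, in percent of the solid substrate charged most ("none" if none brings more than 2 percentage points) (dawn / summer / winter / noon / none)
3. amount of product at 40 min, in percent of the solid substrate charged, after winter

- dawn: doubling the dissolution coefficient of the solid substrate, all else as stated
- summer: doubling the amount of partner, all else as stated
- winter: doubling the amount of free catalyst, all else as stated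
- noon: doubling the solubility of the solid substrate, all else as stated

- as a solid, counted per litre of solution: solid substrate
- the earlier runs were read with a standard deviation of 0.5 percentage points
- candidate steps: catalyst intermediate C -> free catalyst + product; free catalyst + impurity -> spent catalyst; catalyst intermediate B -> catalyst intermediate C; partner + free catalyst -> catalyst intermediate A; starting material + catalyst intermediate A <-> catalyst intermediate B; solid substrate <-> starting material
- at the start none of the solid substrate is in solution

Saturday's run held a quarter of Sunday's solid substrate, yet its last reading is 26.1 mM of product against Sunday's 19.5 mM, so you reckon in product per litre rather than in percent. The excess of free catalyst over impurity is 6.00 mM, and the two readings average 3.80 for the turnover number N, the product per litre made in the time divided by that excess. My reckoning for this flask is therefore 3.51 %, which stands above the forecast of 3.3 %. The forecast names winter as the best change, with 40 % after it, and says “Output is therefore essentially independent of solid loading”.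

The flask gives 4.13 %, which is N = 4.47. Winter adds 18 percentage points, against 2 points for noon, and it ends at 21.8 %.

    catalyst intermediate C → free catalyst + product (k = 0.920 min⁻¹)
    free catalyst + impurity → spent catalyst (k = 92.0 M⁻¹ min⁻¹)
    catalyst intermediate B → catalyst intermediate C (k = 0.810 min⁻¹)
    partner + free catalyst → catalyst intermediate A (k = 0.930 M⁻¹ min⁻¹)
    starting material + catalyst intermediate A ⇌ catalyst intermediate B (K = 0.930 M⁻¹, k = 1.50 M⁻¹ min⁻¹)
    solid substrate ⇌ starting material, rate k6*(cs6 - [starting material]) while solid is left; crystals form when [starting material] > cs6 (solubility = 0.130 M, k = 0.150 min⁻¹)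

Take the neighbour charged with 0.15 M of free catalyst, whose excess is 65.0 mM: the carried N of 3.80 promises 38.0 %, but that flask gives 15.5 %, which is N = 1.55. At 40.0 min the neighbour has 0 % of its impurity left, and catalyst intermediate A holds 36.7 % of its catalyst.

(The numbers in the tables stem from a simulated flask with constants of no real substance; scatter was added.)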